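**Strategy.** Ring A is closed at the C1–C2 bond (labdane numbering) by ruthenium-catalysed ring-rearrangement metathesis. The step exploits that C1 (on quaternary C10) and side-chain carbon C11 (on C9) sit on adjacent ring-B carbons: both are delivered together as a strained cyclobutene by enone–acetylene [2+2] photocycloaddition. Ring strain then drives one operation that opens the cyclobutene, forms C1=C2 with a vinyl ketone at C3 (ring A, trans-fused) and releases C11=C12 as the vinyl handle for the butenolide. The precursor is a cis-fused bicyclo[4.2.0]oct-7-en-2-one (ring B plus cyclobutene) carrying a Nazarov-type keto ester chain (C2–C4, C19) on C5.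

Key step: step 7

Remark: labdane numbering is used throughout (ring A: C1–C5, C10; ring B: C5–C10; side chain C11–C16; C17 on C8; C18 and C19 on C4; C20 on C10). The acryloyl unit is carried as a 3-chloropropanoyl group through step 5, because a free pendant olefin would be captured intramolecularly by the excited enone.

**Step 1**
Reactants: 1 2-methylcyclohex-2-en-1-one
Product: 2 (1R)-2-methylcyclohex-2-en-1-ol
Conditions: (S)-2-methyl-CBS-oxazaborolidine (10 mol %), BH3·SMe2, THF, −20 °C
Reagents that add atoms: none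
Why: Corey–Bakshi–Shibata reduction, in which the (S)-oxazaborolidine should deliver hydride 1,2 to the face that gives the (R)-carbinol, the 2-methylalkenyl arm acting as the large group.

**Step 2**
Reactants: 2 (1R)-2-methylcyclohex-2-en-1-ol; 3 triethyl orthoacetate
Product: 5 ethyl 2-[(1R)-2-methylcyclohex-2-en-1-yl]acetate, via mixed ketene acetal 4 (not isolated)
Conditions: MeC(OEt)3 (neat), EtCO2H (cat.), 140 °C, EtOH distilled off
Reagents that add atoms: none
Why: Johnson–Claisen rearrangement, whose [3,3] shift is suprafacial on the ring, so the C9–O configuration should be transferred to the new C4–C5 bond (C5 set) while the olefin moves to C9=C10.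

**Step 3**
Reactants: 5 ethyl 2-[(1R)-2-methylcyclohex-2-en-1-yl]acetate; 6 3-chloropropanoyl chloride
Product: 7 ethyl 5-chloro-2-[(1R)-2-methylcyclohex-2-en-1-yl]-3-oxopentanoate
Conditions: LiN(iPr)2 (2.1 equiv), THF, −78 °C; then 6, −78 °C; cold 1 M HCl quench
Reagents that add atoms: none
Why: crossed Claisen C-acylation of the ester enolate, the second equivalent of base storing the product as its enolate; C4 stays epimerisable and the primary chloride is the masked vinyl group.

**Step 4**
Reactants: 7 ethyl 5-chloro-2-[(1R)-2-methylcyclohex-2-en-1-yl]-3-oxopentanoate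
Product: 8 ethyl 5-chloro-2-[(1R)-2-methyl-4-oxocyclohex-2-en-1-yl]-3-oxopentanoate
Conditions: CrO3, 3,5-dimethylpyrazole, CH2Cl2, −20 °C
Reagents that add atoms: chromium trioxide, O=[Cr](=O)=O
Why: allylic oxidation with hexavalent chromium at C8, the only allylic ring methylene, should give the conjugated C8 enone, the keto ester and alkyl chloride being as inert here as in chromium-based alcohol oxidations.

**Step 5**
Reactants: 8 ethyl 5-chloro-2-[(1R)-2-methyl-4-oxocyclohex-2-en-1-yl]-3-oxopentanoate; 9 acetylene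
Product: 10 ethyl 5-chloro-2-[(1R,2R,6R)-1-methyl-5-oxobicyclo[4.2.0]oct-7-en-2-yl]-3-oxopentanoate
Conditions: hν (350 nm, Pyrex), C2H2-saturated CH2Cl2, −70 °C, irradiation stopped before full conversion
Reagents that add atoms: none
Why: enone–alkyne [2+2] photocycloaddition through the enone triplet, in which acetylene should add to the C9=C10 face anti to the branched C5 substituent (setting C10, with C1 trans to C4) and the cyclobutene can only be cis-fused (setting C9, to be inverted in step 9).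

**Step 6**
Reactants: 10 ethyl 5-chloro-2-[(1R,2R,6R)-1-methyl-5-oxobicyclo[4.2.0]oct-7-en-2-yl]-3-oxopentanoate
Product: 11 ethyl 2-[(1R,2R,6R)-1-methyl-5-oxobicyclo[4.2.0]oct-7-en-2-yl]-3-oxopent-4-enoate
Conditions: Et3N (1.5 equiv), CH2Cl2, 0 °C; short silica pad; used without storage
Reagents that add atoms: none
Why: E1cB loss of HCl from the β-chloro ketone with a weak amine base should unmask the vinyl ketone without exposing the acid-sensitive cyclobutene ketone to acid.

**Step 7**
Reactants: 11 ethyl 2-[(1R,2R,6R)-1-methyl-5-oxobicyclo[4.2.0]oct-7-en-2-yl]-3-oxopent-4-enoate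
Product: 13 ethyl (4aR,5R,8aR)-5-ethenyl-4a-methyl-2,6-dioxo-1,2,4a,5,6,7,8,8a-octahydronaphthalene-1-carboxylate, via ring-opened triene 12 (not isolated)
Conditions: second-generation Hoveyda–Grubbs catalyst RuCl2(SIMes)(=CH-C6H4-2-OiPr) (5 mol %), ethylene (1 atm), 1,4-benzoquinone (10 mol %), toluene (0.005 M), 60 °C
Reagents that add atoms: ethylene, C=C
Why: Ring-rearrangement metathesis: the ruthenium methylidene formed under ethylene opens the strained cyclobutene to the cis-divinyl ketone 12, whose C10 vinyl group then undergoes ring-closing metathesis with the vinyl ketone to form C1=C2 and expel ethylene. The closest known reaction type is the ring-opening/ring-closing metathesis of photochemically made cyclobutenes that carry a pendant olefin. Ring A closes as a six-membered cyclohexenone, trans-fused to ring B, by ring-closing metathesis between C1 and C2. No new stereocentre is made: C5 and C10 are already fixed, and the C9 vinyl group is left axial (9-epi) for correction in step 9. The step needs ring A closure to win over closure through C11 and over oligomerisation; the trans, diequatorial C1 vinyl and C5 chain allow the six-membered ring while C11 is axial on the opposite face, and ethylene, high dilution and benzoquinone (against olefin migration by ruthenium hydrides) should suppress the rest.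

**Step 8**
Reactants: 13 ethyl (4aR,5R,8aR)-5-ethenyl-4a-methyl-2,6-dioxo-1,2,4a,5,6,7,8,8a-octahydronaphthalene-1-carboxylate
Product: 14 ethyl (1S,4aR,5R,8aS)-5-ethenyl-1,4a-dimethyl-2,6-dioxo-1,2,4a,5,6,7,8,8a-octahydronaphthalene-1-carboxylate
Conditions: K2CO3, MeI, acetone, 0 °C to rt
Reagents that add atoms: iodomethane, CI
Why: C-alkylation of the cyclic β-keto ester enolate, in which MeI should approach C4 anti to the axial C20 methyl, so C18 becomes equatorial and the ester (C19) axial and cis to C20 (the classical podocarpic-type C4 construction); carbonate does not deprotonate the C8 ketone.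

**Step 9**
Reactants: 14 ethyl (1S,4aR,5R,8aS)-5-ethenyl-1,4a-dimethyl-2,6-dioxo-1,2,4a,5,6,7,8,8a-octahydronaphthalene-1-carboxylate
Product: 15 ethyl (1S,4aR,5S,8aS)-5-ethenyl-1,4a-dimethyl-2,6-dioxo-1,2,4a,5,6,7,8,8a-octahydronaphthalene-1-carboxylate
Conditions: DBU (0.3 equiv), toluene, 0 °C to rt, monitored; AcOH quench
Reagents that add atoms: none
Why: base-mediated epimerisation through the C8 dienolate, whose α-reprotonation from the axial direction anti to C20 is favoured both kinetically and thermodynamically and should place the C9 vinyl group equatorial; the ring-A carbonyl has no enolisable hydrogen.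

**Step 10**
Reactants: 15 ethyl (1S,4aR,5S,8aS)-5-ethenyl-1,4a-dimethyl-2,6-dioxo-1,2,4a,5,6,7,8,8a-octahydronaphthalene-1-carboxylate
Product: 17 ethyl (1S,4aS,5R,6S,8aS)-5-ethenyl-6-formyl-1,4a-dimethyl-2-oxo-1,2,4a,5,6,7,8,8a-octahydronaphthalene-1-carboxylate, via methyl enol ether 16 (not isolated)
Conditions: Ph3P(CH2OMe)Cl (3.5 equiv), KN(SiMe3)2 (3.0 equiv), THF, 0 °C to rt; then 2 M HCl, THF, rt; then DBU (0.2 equiv), CH2Cl2, rt
Reagents that add atoms: (methoxymethyl)triphenylphosphonium chloride, COC[P+](c1ccccc1)(c1ccccc1)c1ccccc1.[Cl-]; water, O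
Why: Wittig methoxymethylenation of the C8 ketone (the C3 carbonyl is conjugated and neopentyl), enol ether hydrolysis and base equilibration of the α-branched aldehyde should place the formyl group equatorial, trans to the C9 vinyl group and away from axial C20 (C8 set under thermodynamic control).

**Step 11**
Reactants: 17 ethyl (1S,4aS,5R,6S,8aS)-5-ethenyl-6-formyl-1,4a-dimethyl-2-oxo-1,2,4a,5,6,7,8,8a-octahydronaphthalene-1-carboxylate
Product: 18 ethyl (1S,4aS,5R,6S,8aS)-5-ethenyl-6-formyl-1,4a-dimethyl-2-oxodecahydronaphthalene-1-carboxylate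
Conditions: [(Ph3P)CuH]6 (Stryker's reagent, monovalent copper hydride), H2O (5 equiv), benzene, rt
Reagents that add atoms: none
Why: Stryker conjugate reduction should saturate the C1=C2 enone chemoselectively, leaving the isolated vinyl group, the aldehyde and the ester untouched.

**Step 12**
Reactants: 18 ethyl (1S,4aS,5R,6S,8aS)-5-ethenyl-6-formyl-1,4a-dimethyl-2-oxodecahydronaphthalene-1-carboxylate
Product: 19 (1R,2R,4aS,5R,6S,8aS)-5-ethenyl-1,6-bis(hydroxymethyl)-1,4a-dimethyldecahydronaphthalen-2-ol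
Conditions: LiAlH4, THF, 0 °C to rt; Rochelle salt work-up
Reagents that add atoms: none
Why: global hydride reduction of aldehyde, ester and ketone, in which axial hydride attack on C3 from the face opposite the axial C19 and C20 groups should give the equatorial 3-hydroxyl cis to C19 (C3 set).

**Step 13**
Reactants: 19 (1R,2R,4aS,5R,6S,8aS)-5-ethenyl-1,6-bis(hydroxymethyl)-1,4a-dimethyldecahydronaphthalen-2-ol; 20 3-bromofuran-2(5H)-one
Product: 22 14-deoxy-17-hydroxyandrographolide, via B-alkyl-9-BBN adduct 21 (not isolated)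
Conditions: 9-BBN (4.5 equiv), THF, 0 °C to rt; then H2O, Cs2CO3, 20, PdCl2(dppf) (10 mol %, divalent palladium precatalyst), AsPh3, DMF, rt; pH 5 buffer work-up
Reagents that add atoms: none
Why: anti-Markovnikov hydroboration of the vinyl group and B-alkyl Suzuki–Miyaura coupling with the α-bromobutenolide should form C12–C13, the three hydroxyls being carried as borinates that hydrolyse under the aqueous coupling and work-up conditions.

**Compound list**

1 | 2-methylcyclohex-2-en-1-one | CC1=CCCCC1=O | starting material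
2 | (1R)-2-methylcyclohex-2-en-1-ol | O[C@@H]1CCCC=C1C | intermediate
3 | triethyl orthoacetate | CC(OCC)(OCC)OCC | starting material
4 | 1-ethoxy-1-{[(1R)-2-methylcyclohex-2-en-1-yl]oxy}ethene (mixed ketene acetal) | C=C(OCC)O[C@@H]1CCCC=C1C | intermediate
5 | ethyl 2-[(1R)-2-methylcyclohex-2-en-1-yl]acetate | CCOC(=O)C[C@H]1CCCC=C1C | intermediate
6 | 3-chloropropanoyl chloride | O=C(Cl)CCCl | starting material
7 | ethyl 5-chloro-2-[(1R)-2-methylcyclohex-2-en-1-yl]-3-oxopentanoate (both C2 epimers) | CCOC(=O)C(C(=O)CCCl)[C@H]1CCCC=C1C | intermediate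
8 | ethyl 5-chloro-2-[(1R)-2-methyl-4-oxocyclohex-2-en-1-yl]-3-oxopentanoate (both C2 epimers) | CCOC(=O)C(C(=O)CCCl)[C@H]1CCC(=O)C=C1C | intermediate
9 | acetylene | C#C | starting material
10 | ethyl 5-chloro-2-[(1R,2R,6R)-1-methyl-5-oxobicyclo[4.2.0]oct-7-en-2-yl]-3-oxopentanoate | CCOC(=O)C(C(=O)CCCl)[C@H]1CCC(=O)[C@@H]2C=C[C@]12C | intermediate
11 | ethyl 2-[(1R,2R,6R)-1-methyl-5-oxobicyclo[4.2.0]oct-7-en-2-yl]-3-oxopent-4-enoate | CCOC(=O)C(C(=O)C=C)[C@H]1CCC(=O)[C@@H]2C=C[C@]12C | intermediate
12 | ethyl 2-[(1R,2R,3R)-2,3-diethenyl-2-methyl-4-oxocyclohexyl]-3-oxopent-4-enoate | CCOC(=O)C(C(=O)C=C)[C@H]1CCC(=O)[C@H](C=C)[C@]1(C)C=C | intermediate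
13 | ethyl (4aR,5R,8aR)-5-ethenyl-4a-methyl-2,6-dioxo-1,2,4a,5,6,7,8,8a-octahydronaphthalene-1-carboxylate (C1 epimers and enol) | CCOC(=O)C1[C@H]2CCC(=O)[C@H](C=C)[C@]2(C)C=CC1=O | intermediate
14 | ethyl (1S,4aR,5R,8aS)-5-ethenyl-1,4a-dimethyl-2,6-dioxo-1,2,4a,5,6,7,8,8a-octahydronaphthalene-1-carboxylate | C[C@]1(C(=O)OCC)[C@H]2CCC(=O)[C@H](C=C)[C@]2(C)C=CC1=O | intermediate
15 | ethyl (1S,4aR,5S,8aS)-5-ethenyl-1,4a-dimethyl-2,6-dioxo-1,2,4a,5,6,7,8,8a-octahydronaphthalene-1-carboxylate | C[C@]1(C(=O)OCC)[C@H]2CCC(=O)[C@@H](C=C)[C@]2(C)C=CC1=O | intermediate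
16 | ethyl (1S,4aR,5S,8aS)-5-ethenyl-6-(methoxymethylidene)-1,4a-dimethyl-2-oxo-1,2,4a,5,6,7,8,8a-octahydronaphthalene-1-carboxylate (E/Z mixture) | C[C@]1(C(=O)OCC)[C@H]2CCC(=COC)[C@@H](C=C)[C@]2(C)C=CC1=O | intermediate
17 | ethyl (1S,4aS,5R,6S,8aS)-5-ethenyl-6-formyl-1,4a-dimethyl-2-oxo-1,2,4a,5,6,7,8,8a-octahydronaphthalene-1-carboxylate | C[C@]1(C(=O)OCC)[C@H]2CC[C@H](C=O)[C@@H](C=C)[C@]2(C)C=CC1=O | intermediate
18 | ethyl (1S,4aS,5R,6S,8aS)-5-ethenyl-6-formyl-1,4a-dimethyl-2-oxodecahydronaphthalene-1-carboxylate | C[C@]1(C(=O)OCC)[C@H]2CC[C@H](C=O)[C@@H](C=C)[C@]2(C)CCC1=O | intermediate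
19 | (1R,2R,4aS,5R,6S,8aS)-5-ethenyl-1,6-bis(hydroxymethyl)-1,4a-dimethyldecahydronaphthalen-2-ol | C[C@]1(CO)[C@H]2CC[C@H](CO)[C@@H](C=C)[C@]2(C)CC[C@H]1O | intermediate
20 | 3-bromofuran-2(5H)-one | O=C1OCC=C1Br | starting material
21 | B-alkyl-9-BBN adduct of 19 (9-borabicyclo[3.3.1]nonan-9-yl on C12 and on the three oxygens) | C[C@]1(COB3C4CCCC3CCC4)[C@H]2CC[C@H](COB3C4CCCC3CCC4)[C@@H](CCB3C4CCCC3CCC4)[C@]2(C)CC[C@H]1OB3C4CCCC3CCC4 | intermediate
22 | 14-deoxy-17-hydroxyandrographolide, 3-{2-[(1R,2S,4aS,5R,6R,8aS)-6-hydroxy-2,5-bis(hydroxymethyl)-5,8a-dimethyldecahydronaphthalen-1-yl]ethyl}furan-2(5H)-one | C[C@]1(CO)[C@H]2CC[C@H](CO)[C@@H](CCC3=CCOC3=O)[C@]2(C)CC[C@H]1O | target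

**Step count.** Total: 13 steps. Longest linear sequence: 13 steps (1 to 22).

**Steps most likely to fail**

1. Step 10. The basic ylide may deprotonate the doubly activated C9–H (enolisation instead of olefination), and selectivity between the two ketones may be incomplete. Fallback, from 15 back to 17: non-basic addition of Me3SiCH2Li/CeCl3 to the C8 ketone should give the β-hydroxysilane F1. Peterson elimination (HF·pyridine) gives the 8(17)-methylidene compound F2. mCPBA epoxidises the electron-richer 1,1-disubstituted olefin to the spiro-epoxide F3. Meinwald rearrangement with MgBr2·OEt2 followed by DBU equilibration returns to aldehyde 17.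

2. Step 9. The vinyl double bond may migrate into conjugation with the C8 ketone, or epimerisation of the poorly aligned equatorial C9–H may stall. Fallback, from 14 back to 15: Me3SiOTf/Et3N should give the conjugated silyl dienol ether F4, which erases C9. Kinetic α-protonation at −78 °C (Bu4NF buffered with AcOH), axial and anti to C20, returns to 15.

3. Step 13. The free hydroxyls consume borane, and base-induced decomposition of the bromobutenolide may outrun the slow alkyl transmetalation. Fallback, from 19 back to 22: silylation (tBuMe2SiOTf, 2,6-lutidine) gives the tris-silyl ether F5. Hydroboration–oxidation (9-BBN; NaBO3) gives the primary alcohol F6, and I2/PPh3/imidazole gives the iodide F7. Alkylation of the lithium enolate of 3-(phenylsulfanyl)oxolan-2-one gives the α-phenylsulfanyl lactone F8. mCPBA at −78 °C gives the sulfoxide F9, and thermal syn-elimination (toluene, 110 °C) gives the silylated butenolide F10. HF·pyridine then releases 22.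

**Further compounds**

F1 | step 10 | β-hydroxysilane: 8-hydroxy-8-[(trimethylsilyl)methyl] adduct of 15 (C8 epimers) | C[C@]1(C(=O)OCC)[C@H]2CCC(O)(C[Si](C)(C)C)[C@@H](C=C)[C@]2(C)C=CC1=O
F2 | step 10 | 8(17)-methylidene analogue of 15 | C[C@]1(C(=O)OCC)[C@H]2CCC(=C)[C@@H](C=C)[C@]2(C)C=CC1=O
F3 | step 10 | 8,17-spiro-epoxide of F2 (C8 epimers) | C[C@]1(C(=O)OCC)[C@H]2CCC3(CO3)[C@@H](C=C)[C@]2(C)C=CC1=O
F4 | step 9 | 8-(trimethylsilyloxy)-8,9-ene dienol ether of 14 | C[C@]1(C(=O)OCC)[C@H]2CCC(O[Si](C)(C)C)=C(C=C)[C@]2(C)C=CC1=O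
F5 | step 13 | tris(tert-butyldimethylsilyl) ether of 19 | C[C@]1(CO[Si](C)(C)C(C)(C)C)[C@H]2CC[C@H](CO[Si](C)(C)C(C)(C)C)[C@@H](C=C)[C@]2(C)CC[C@H]1O[Si](C)(C)C(C)(C)C
F6 | step 13 | 12-hydroxy compound (primary alcohol from F5) | C[C@]1(CO[Si](C)(C)C(C)(C)C)[C@H]2CC[C@H](CO[Si](C)(C)C(C)(C)C)[C@@H](CCO)[C@]2(C)CC[C@H]1O[Si](C)(C)C(C)(C)C
F7 | step 13 | 12-iodo compound | C[C@]1(CO[Si](C)(C)C(C)(C)C)[C@H]2CC[C@H](CO[Si](C)(C)C(C)(C)C)[C@@H](CCI)[C@]2(C)CC[C@H]1O[Si](C)(C)C(C)(C)C
F8 | step 13 | α-alkyl-α-(phenylsulfanyl)-γ-butyrolactone (C13 epimers) | C[C@]1(CO[Si](C)(C)C(C)(C)C)[C@H]2CC[C@H](CO[Si](C)(C)C(C)(C)C)[C@@H](CCC3(Sc4ccccc4)CCOC3=O)[C@]2(C)CC[C@H]1O[Si](C)(C)C(C)(C)C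
F9 | step 13 | sulfoxide of F8 | C[C@]1(CO[Si](C)(C)C(C)(C)C)[C@H]2CC[C@H](CO[Si](C)(C)C(C)(C)C)[C@@H](CCC3(S(=O)c4ccccc4)CCOC3=O)[C@]2(C)CC[C@H]1O[Si](C)(C)C(C)(C)C
F10 | step 13 | tris(tert-butyldimethylsilyl) ether of 22 | C[C@]1(CO[Si](C)(C)C(C)(C)C)[C@H]2CC[C@H](CO[Si](C)(C)C(C)(C)C)[C@@H](CCC3=CCOC3=O)[C@]2(C)CC[C@H]1O[Si](C)(C)C(C)(C)C
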